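## Structural features

The target is an alkyl aryl ether between O7 of a 6,8-dimethoxycoumarin and C11, a CH2 group on the quaternary carbon C9 of a trans-decalin. Ring A is C1–C5 and C10 and carries the C3 ketone; ring B is C5–C10. The decalin has five contiguous stereocentres, C4–C5–C10–C9–C8 (4S,5R,8S,9S,10S). C5 and C9 are quaternary and 1,3-related, with both methyl groups axial on the α face; the C8 methyl is axial on the β face (trans to the C9 methyl), H-10 is β, and the C4 methyl is equatorial. C4 lies next to the ketone and is the thermodynamically favoured epimer, so it can be corrected at the end; the other four centres must be built. The fragile groups are the coumarin lactone (base, hydride, organometallics), its C3=C4 bond (hydrogenation) and the enolisable ketone. C11 is neopentyl, so substitution at that carbon is not realistic. The real difficulty is the vicinal pair C8 (tertiary) and C9 (quaternary) with trans-diaxial methyl groups beside the ring fusion, together with the ether from a neopentyl alcohol to a phenol oxygen flanked by two methoxy groups. The key step exploits the fact that C9 is bonded to C8 and also carries C11: with C11 as a carboxyl carbon and an oxygen on C6, a δ-lactone O–C11(=O)–C9–C10–C5–C6 fused to ring A and bearing a propenyl group (C7=C8) on C6 becomes, after enolisation, the array C9=C11–O–C6–C7=C8, whose [3,3] shift forms C8–C9 and ring B. Re-deriving the stereochemical course (suprafacial shift through the enforced boat) shows that the 6R lactone, with the propenyl group cis to the C5 methyl and an E double bond, maps onto 8S,9S. The configurations of lactone 16 and acid 19 therefore need no correction. What is improved is how C6, the alkene geometry and the absolute configuration are secured.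

## Logic of the disconnections

25 to 24: the C3 carbonyl is masked as a dioxolane (two C3–O bonds). The ketone would not survive LiAlH4, would be enolised by LDA and could be α-arylated under palladium catalysis. The demand is a final hydrolysis mild enough for the coumarin; it also lets C4 settle in its stable configuration.

24 to 21 and 23 (23 from 22): the aryl C7–O bond is cut, not the C11–O bond. C11 is neopentyl, so the alcohol must act as the nucleophile at oxygen. The gain is full convergence on commercial 22. The demand is a catalytic C–O coupling at an aryl sulfonate with two ortho substituents, run after all hydrogenation and hydride steps.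

21 to 20 to 19: the C6=C7 double bond is reintroduced and C11 is raised to the acid level. This reveals a γ,δ-unsaturated acid (C11–C9–C8–C7=C6), the retron of a Claisen rearrangement. The forward demand is reduction of a hindered acid and a hydrogenation that creates no stereocentre.

19 to 16: the C8–C9 bond is cut and the C6–O bond to the C11 carboxyl is re-formed. Ring B, the quaternary C9 and the tertiary C8 are traced back to one carbinol centre (C6) and one E alkene, and the configuration at C9 becomes irrelevant. The demand is a boat-like [3,3] shift inside a trans-fused bicycle, with pure 6R configuration and pure E geometry.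

16 to 13 and 14: the lactone C11–O bond and the C6–C7 bond are cut, giving an aldehyde and an E-propenyl nucleophile. C6 is then a reagent-controlled centre. The demand is a chemoselective, geometry-retaining alkenyl transfer to a neopentyl aldehyde in the presence of an ester.

13 to 11 to 10 to 8: the formyl group is traced to a vinyl group (C6=CH2 cleaved oxidatively), the ketal to the ketone, and the C5–C6 bond to a conjugate addition. C5 and C4 are thereby relayed from C10. The demand is 1,4-addition to a tetrasubstituted enone on the face away from the C10 side chain.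

8 to 7 to 6: the C5–CH3 bond is cut (conjugate addition, then re-oxidation). An annulation with an aldehyde donor delivers the enone with hydrogen on C5, which allows a catalytic asymmetric ring synthesis. The demand is a regiospecific dehydrogenation.

6 to 3 and 4 (3 from 1): the C10–C1 bond (Michael) and the C4=C5 bond (aldol) are cut. C10 is the α-carbon of an aldehyde, so enamine catalysis can set the only centre that is not relayed. The gain is two simple commercial pieces. The demand is high face control and ring closure before the aldehyde can enolise.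

## Other disconnections considered

Alternative 1: The cut goes through the benzene ring of the coumarin at C4a–C8a, tracing the arene to a four-membered ring that already carries the three oxygen substituents. In the forward sense, cyclobutenone A2 would come from a dialkyl squarate by alkenyl addition, O-methylation and exchange of the vinylogous-ester methoxy group for the alkoxide of 21. On heating it would open (4π) to a dienylketene, whose 6π closure and tautomerisation give phenol A1; acetal hydrolysis, Wittig olefination with lactonisation, and ketal hydrolysis would follow. In its favour, the hindered oxygen of 21 is attached by addition–elimination at an electron-poor four-membered ring and not by metal-catalysed coupling at a crowded arene; on the certainty of that C–O bond it is the better plan. The substitution pattern is unambiguous, and no base-sensitive coumarin exists until the end. Against it, about five operations follow 21 instead of two, all on the most valuable intermediate; acetal and ketal must survive the thermolysis; and 22 is not used. It does nothing for the decalin, which would still need step 9. Mechanistically both plans rest on thermal pericyclic steps of predictable course and are equal there; on step economy the chosen plan is shorter.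

Alternative 2: The cut removes C5–C10 and C8–C9 together, so both carbocycles come from an open chain. Trienal A4 (E-2-methyl enal, a four-atom tether carrying the ketal and C4, and a diene with methyl groups on C5 and C8) would cyclise on heating or with Me2AlCl to aldehyde A3, and one hydride reduction would give 20. In its favour, it forms two rings, two bonds and four stereocentres in one step, against one ring, one bond and two stereocentres in step 9, and C11 arrives at the aldehyde level; on bond economy it is the better plan, and on step count probably the equal. Against it, both new bonds form at fully substituted carbons. The trans fusion requires the C5 methyl to be the inside substituent of the diene, which disfavours the s-cis conformer. The relative configuration depends on endo/exo preference and on face selection from the remote C4 centre alone. Me2AlCl may also open the dioxolane. In step 9, by contrast, the tethered boat leaves a single topology, so C8 and C9 follow from C6 and the alkene geometry.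

Alternative 3: The cut removes O1–C8a and C4–C4a, so the pyranone is traced to a salicylaldehyde made from an aryne. Iodoaryl triflate A6 would undergo iodine–magnesium exchange with iPrMgCl·LiCl and lose triflate to give the C4a–C8a aryne. Dimethylformamide would add with oxygen at C8a (next to boron) and carbon at C4a through a transient four-membered ring, and hydrolysis would give aldehyde A5. Oxidation of the C–B bond, O-methylation at C8, Wittig olefination with lactonisation, and ketal hydrolysis would follow. In its favour, the regiochemistry of O1 and C4 is set by the boryl group at low temperature, and the coumarin is formed last; on mildness towards the lactone it is the better plan. Against it, A6 is a hexasubstituted benzene that must already carry the neopentyl ether, so the hard C–O bond is only moved to an earlier arene (equal at best). The boronate may be attacked by the Grignard reagent, two phenolic hydroxyl groups must later be told apart, and four steps follow the key step. The chosen plan is shorter and uses 22 as bought.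

Key step: step 9

Remark on the chemistry: C9 is a mixture of epimers in every compound up to 16 (drawn without configuration; erased in step 9). Drimane-type locants are used throughout (ring A: C1–C5, C10; ring B: C5–C10; C11 on C9).

## Route

Step 1
Reactants: 1 ethyl 2-methylpent-4-enoate
Product: 3 ethyl 2-methyl-4-oxobutanoate, via secondary ozonide 2 (not isolated)
Conditions: O3, CH2Cl2, −78 °C; Me2S, −78 °C to rt
Reagents that add atoms: ozone, [O-][O+]=O
Why: Ozonolysis of a terminal alkene with reductive work-up; the ester is inert, and the racemic centre (later C9) does not matter because step 9 erases it.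

Step 2
Reactants: 3 ethyl 2-methyl-4-oxobutanoate; 4 pent-1-en-3-one
Product: 6 ethyl 2-[(1S)-3-methyl-4-oxocyclohex-2-en-1-yl]propanoate, via keto aldehyde 5 (not isolated)
Conditions: (R)-2-[methoxy(diphenyl)methyl]pyrrolidine (5 mol%), ethyl 3,4-dihydroxybenzoate (20 mol%), neat, 4 °C; then TsOH·H2O (10 mol%), toluene, 80 °C
Reagents that add atoms: none
Why: Enamine-catalysed asymmetric Michael addition of an aldehyde to a vinyl ketone, then acid-catalysed intramolecular aldol condensation (Robinson-type annulation). The diarylmethyl group of the catalyst shields one face of the E-enamine, so C10 should be set as 3R in 5 (1S in 6 by the change of CIP priorities); the (R)-catalyst is the enantiomer the shielding model assigns to this sense. Only the six-membered aldol ring is geometrically possible.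

Step 3
Reactants: 6 ethyl 2-[(1S)-3-methyl-4-oxocyclohex-2-en-1-yl]propanoate
Product: 7 ethyl 2-[(1S,2R)-2,3-dimethyl-4-(trimethylsilyloxy)cyclohex-3-en-1-yl]propanoate
Conditions: MeMgBr, CuBr·SMe2 (10 mol%), Me3SiCl, THF, −78 °C; Et3N, cold aq. NaHCO3
Reagents that add atoms: methylmagnesium bromide, C[Mg]Br; chlorotrimethylsilane, C[Si](C)(C)Cl
Why: Copper-catalysed conjugate addition with silyl trapping; methyl should add trans to the C10 side chain (this C5 centre is removed again in step 4), and the enolate is fixed regiospecifically as the C3–C4 silyl enol ether. The ester is not attacked at −78 °C.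

Step 4
Reactants: 7 ethyl 2-[(1S,2R)-2,3-dimethyl-4-(trimethylsilyloxy)cyclohex-3-en-1-yl]propanoate
Product: 8 ethyl 2-[(1R)-2,3-dimethyl-4-oxocyclohex-2-en-1-yl]propanoate
Conditions: Pd(OAc)2 (1.05 equiv), MeCN, rt to 40 °C
Reagents that add atoms: none
Why: Saegusa–Ito oxidation: the palladium enolate formed from the silyl enol ether loses the ring hydrogen on C5 by β-hydride elimination, giving the conjugated tetrasubstituted C4=C5 enone. C10 is untouched (its label changes only through CIP priorities).

Step 5
Reactants: 8 ethyl 2-[(1R)-2,3-dimethyl-4-oxocyclohex-2-en-1-yl]propanoate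
Product: 10 ethyl 2-[(1R,2R,3S)-2,3-dimethyl-4-oxo-2-vinylcyclohexyl]propanoate, via silyl enol ether 9 (not isolated)
Conditions: CH2=CHMgBr, CuBr·SMe2 (20 mol%), Me3SiCl, DMPU, THF, −78 to −30 °C; then 1 M HCl, THF, 0 °C
Reagents that add atoms: vinylmagnesium bromide, C=C[Mg]Br
Why: Silyl-accelerated copper-catalysed 1,4-addition to a β,β-disubstituted enone. Allylic strain with the C5 methyl holds the C10 side chain pseudo-axial, so vinyl should enter axially on the opposite face (C6 trans to C9; C5 set). Axial protonation of 9 on the face away from the axial C5 methyl gives the equatorial C4 methyl, which is also the thermodynamic epimer.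

Step 6
Reactants: 10 ethyl 2-[(1R,2R,3S)-2,3-dimethyl-4-oxo-2-vinylcyclohexyl]propanoate
Product: 11 ethyl 2-[(6S,7R,8R)-6,7-dimethyl-7-vinyl-1,4-dioxaspiro[4.5]decan-8-yl]propanoate
Conditions: (Me3SiOCH2)2, Me3SiOTf (5 mol%), CH2Cl2, −78 to −20 °C; pyridine
Reagents that add atoms: 1,2-bis(trimethylsilyloxy)ethane, C[Si](C)(C)OCCO[Si](C)(C)C
Why: Noyori ketalisation under aprotic conditions, which neither transesterifies the ethyl ester nor epimerises C4. The dioxolane is needed to carry C3 through LDA, LiAlH4 and the basic etherification.

Step 7
Reactants: 11 ethyl 2-[(6S,7R,8R)-6,7-dimethyl-7-vinyl-1,4-dioxaspiro[4.5]decan-8-yl]propanoate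
Product: 13 ethyl 2-[(6S,7R,8R)-7-formyl-6,7-dimethyl-1,4-dioxaspiro[4.5]decan-8-yl]propanoate, via secondary ozonide 12 (not isolated)
Conditions: O3, CH2Cl2, −78 °C; PPh3, −78 °C to rt
Reagents that add atoms: ozone, [O-][O+]=O
Why: Ozonolysis with reductive work-up; the aldehyde has no α-hydrogen and cannot epimerise, and ketal and ester are inert.

Step 8
Reactants: 13 ethyl 2-[(6S,7R,8R)-7-formyl-6,7-dimethyl-1,4-dioxaspiro[4.5]decan-8-yl]propanoate; 14 propyne
Product: 16 trans-fused δ-lactone (4S,5R,6R,10R)-3,3-ethylenedioxy-4,5,9-trimethyl-6-[(E)-prop-1-enyl]-11,6-olide (C9 epimers), via hydroxy ester 15 (not isolated)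
Conditions: 14, Cy2BH, hexane, 0 °C; Et2Zn, −78 °C; (+)-MIB (5 mol%), 13, toluene, −20 to 0 °C; then 45 °C; aq. NH4Cl
Reagents that add atoms: none
Why: Catalytic asymmetric alkenylzinc addition (alkyne hydroboration, boron-to-zinc exchange, amino-alcohol-accelerated transfer). Syn hydroboration fixes the E geometry, and the zinc reagent leaves the ester alone. The (2R)-morpholinoisoborneol ligand should direct the propenyl group to the Re face of the aldehyde (Noyori model), setting 6R. The zinc alkoxide of 15 then closes onto the ethyl ester, helped by the quaternary C5.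

Step 9
Reactants: 16 trans-fused δ-lactone (4S,5R,6R,10R)-3,3-ethylenedioxy-4,5,9-trimethyl-6-[(E)-prop-1-enyl]-11,6-olide (C9 epimers)
Product: 19 (4S,5R,8S,9S,10S)-3,3-ethylenedioxy-4,5,8,9-tetramethyl-6-ene-trans-decalin-9-carboxylic acid, via silyl ketene acetal 17 (not isolated), via silyl ester 18 (not isolated)
Conditions: LDA, tBuMe2SiCl, DMPU, THF, −78 °C to rt; toluene, 110 °C (sealed tube, to 140 °C if required); AcOH–THF–H2O, rt
Reagents that add atoms: none
Why: LDA removes the C9 hydrogen of either epimer, and O-silylation in situ gives the endocyclic ketene acetal 17, so the configuration at C9 is erased. On heating, 17 should undergo an Ireland–Claisen [3,3]-sigmatropic shift across C9=C11–O–C6–C7=C8: C8–C9 forms as C6–O breaks, giving silyl ester 18; the closest known reaction type is the ring contraction of alkenyl-substituted lactone silyl ketene acetals to cycloalkene carboxylic acids. Ring B is closed by this sigmatropic bond formation within a 2-oxabicyclo[2.2.2]octene-like boat array, the six-membered lactone contracting to the carbocycle C5–C6=C7–C8–C9–C10; no chair is possible because C5 must end cis to C8 across the new C6=C7 bond. C9 is controlled by C6: the propenyl arm can reach the ketene acetal only on the lactone face on which it stands (cis to the C5 methyl), so C8 bonds there and the C9 methyl ends α with C11 β (9S). C8 is controlled by the E geometry: in the boat the methyl trans to C6 points outwards and ends trans to the C9 methyl (8S). The step needs rearrangement to outrun C-silylation, desilylation and ionisation of the allylic C6–O bond; in situ trapping in THF–DMPU gives the O-silyl species, C5 is quaternary so no β-elimination can start there, and the thermolysis is aprotic. The trans fusion holds the C9–C10–C5–C6 dihedral angle near 60°, so the boat must be skewed; models suggest that for the 6R epimer this skew keeps C10 near the plane of the O–C11=C9 unit and C5 near the plane of the allyl unit, whereas the 6S epimer would need the opposite skew and should be left behind.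

Step 10
Reactants: 19 (4S,5R,8S,9S,10S)-3,3-ethylenedioxy-4,5,8,9-tetramethyl-6-ene-trans-decalin-9-carboxylic acid
Product: 20 (4S,5R,8S,9S,10S)-3,3-ethylenedioxy-4,5,8,9-tetramethyl-6-ene-trans-decalin-9-methanol
Conditions: LiAlH4, THF, 0 °C to reflux; Fieser work-up
Reagents that add atoms: none
Why: Hydride reduction of a carboxylic acid to the primary alcohol; the quaternary C9 slows but should not prevent it, and the ketal and the isolated alkene are inert.

Step 11
Reactants: 20 (4S,5R,8S,9S,10S)-3,3-ethylenedioxy-4,5,8,9-tetramethyl-6-ene-trans-decalin-9-methanol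
Product: 21 (4S,5R,8S,9S,10S)-3,3-ethylenedioxy-4,5,8,9-tetramethyl-trans-decalin-9-methanol
Conditions: H2 (1 atm), Pd/C, EtOAc, rt
Reagents that add atoms: none
Why: Heterogeneous hydrogenation of the cis-disubstituted C6=C7 bond, which creates no stereocentre. It is done before the coumarin is attached because the coumarin C3=C4 bond would also be reduced.

Step 12
Reactants: 22 isofraxidin
Product: 23 6,8-dimethoxy-2-oxo-2H-chromen-7-yl trifluoromethanesulfonate
Conditions: Tf2O, pyridine, CH2Cl2, 0 °C
Reagents that add atoms: trifluoromethanesulfonic anhydride, O=S(=O)(OS(=O)(=O)C(F)(F)F)C(F)(F)F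
Why: O-Sulfonylation of an acidic phenol; the lactone is untouched under these conditions.

Step 13
Reactants: 21 (4S,5R,8S,9S,10S)-3,3-ethylenedioxy-4,5,8,9-tetramethyl-trans-decalin-9-methanol; 23 6,8-dimethoxy-2-oxo-2H-chromen-7-yl trifluoromethanesulfonate
Product: 24 6,8-dimethoxy-7-{[(4S,5R,8S,9S,10S)-3,3-ethylenedioxy-4,5,8,9-tetramethyl-trans-decalin-9-yl]methoxy}-2H-chromen-2-one
Conditions: Pd2(dba)3 (2.5 mol%), tBuBrettPhos (6 mol%), Cs2CO3, toluene, 80 °C
Reagents that add atoms: none
Why: Palladium-catalysed C–O cross-coupling of a primary alcohol (Buchwald–Hartwig etherification): oxidative addition of zerovalent palladium to the aryl sulfonate, alkoxide exchange, reductive elimination. The bond is made at oxygen, so the neopentyl carbon is not a reaction centre, and the palladium alkoxide of 21 has no β-hydrogen (C9 is quaternary). The ketal prevents α-arylation of the ketone.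

Step 14
Reactants: 24 6,8-dimethoxy-7-{[(4S,5R,8S,9S,10S)-3,3-ethylenedioxy-4,5,8,9-tetramethyl-trans-decalin-9-yl]methoxy}-2H-chromen-2-one
Product: 25 7-{[(1S,2S,4aR,5S,8aS)-1,2,4a,5-tetramethyl-6-oxodecahydronaphthalen-1-yl]methoxy}-6,8-dimethoxy-2H-chromen-2-one
Conditions: 1 M HCl, THF, rt
Reagents that add atoms: water, O
Why: Acid hydrolysis of the dioxolane; coumarin and aryl ether tolerate dilute acid. Any C4 epimer should equilibrate through the enol to the equatorial methyl, which is the configuration of the target.

## Compound list

1 | ethyl 2-methylpent-4-enoate (racemic) | CCOC(=O)C(C)CC=C | starting material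
2 | ethyl 2-methyl-3-(1,2,4-trioxolan-3-yl)propanoate (secondary ozonide of 1) | CCOC(=O)C(C)CC1OCOO1 | intermediate
3 | ethyl 2-methyl-4-oxobutanoate (racemic) | CCOC(=O)C(C)CC=O | intermediate
4 | pent-1-en-3-one (ethyl vinyl ketone) | CCC(=O)C=C | starting material
5 | ethyl (3R)-3-formyl-2-methyl-6-oxooctanoate (C2 epimers; C3 is C10) | CCOC(=O)C(C)[C@H](C=O)CCC(=O)CC | intermediate
6 | ethyl 2-[(1S)-3-methyl-4-oxocyclohex-2-en-1-yl]propanoate (C9 epimers) | CCOC(=O)C(C)[C@@H]1C=C(C)C(=O)CC1 | intermediate
7 | ethyl 2-[(1S,2R)-2,3-dimethyl-4-(trimethylsilyloxy)cyclohex-3-en-1-yl]propanoate (2-methyl trans to the side chain) | CCOC(=O)C(C)[C@@H]1[C@@H](C)C(C)=C(O[Si](C)(C)C)CC1 | intermediate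
8 | ethyl 2-[(1R)-2,3-dimethyl-4-oxocyclohex-2-en-1-yl]propanoate | CCOC(=O)C(C)[C@@H]1C(C)=C(C)C(=O)CC1 | intermediate
9 | ethyl 2-[(1R,2R)-2,3-dimethyl-4-(trimethylsilyloxy)-2-vinylcyclohex-3-en-1-yl]propanoate | CCOC(=O)C(C)[C@H]1CCC(O[Si](C)(C)C)=C(C)[C@]1(C)C=C | intermediate
10 | ethyl 2-[(1R,2R,3S)-2,3-dimethyl-4-oxo-2-vinylcyclohexyl]propanoate (vinyl trans to the side chain; the two methyl groups cis) | CCOC(=O)C(C)[C@H]1CCC(=O)[C@@H](C)[C@]1(C)C=C | intermediate
11 | ethyl 2-[(6S,7R,8R)-6,7-dimethyl-7-vinyl-1,4-dioxaspiro[4.5]decan-8-yl]propanoate | CCOC(=O)C(C)[C@H]1CCC2(OCCO2)[C@@H](C)[C@]1(C)C=C | intermediate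
12 | ethyl 2-[(6S,7R,8R)-6,7-dimethyl-7-(1,2,4-trioxolan-3-yl)-1,4-dioxaspiro[4.5]decan-8-yl]propanoate (secondary ozonide of 11) | CCOC(=O)C(C)[C@H]1CCC2(OCCO2)[C@@H](C)[C@]1(C)C1OCOO1 | intermediate
13 | ethyl 2-[(6S,7R,8R)-7-formyl-6,7-dimethyl-1,4-dioxaspiro[4.5]decan-8-yl]propanoate | CCOC(=O)C(C)[C@H]1CCC2(OCCO2)[C@@H](C)[C@]1(C)C=O | intermediate
14 | propyne | CC#C | starting material
15 | ethyl 2-{(6S,7R,8R)-7-[(1R,2E)-1-hydroxybut-2-en-1-yl]-6,7-dimethyl-1,4-dioxaspiro[4.5]decan-8-yl}propanoate (zinc alkoxide in the flask) | CCOC(=O)C(C)[C@H]1CCC2(OCCO2)[C@@H](C)[C@]1(C)[C@H](O)/C=C/C | intermediate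
16 | trans-fused δ-lactone: ring A (C3 dioxolane, 4S methyl, 5R methyl, 10R) fused at C5–C10 to O–C11(=O)–C9H(CH3)–C10–C5–C6H[(E)-prop-1-enyl]; 6R, propenyl cis to the C5 methyl; both C9 epimers | O=C1C(C)[C@H]2CCC3(OCCO3)[C@@H](C)[C@]2(C)[C@@H](/C=C/C)O1 | intermediate
17 | tert-butyldimethylsilyl ketene acetal of 16 (endocyclic C9=C11) | CC(C)(C)[Si](C)(C)OC1=C(C)[C@H]2CCC3(OCCO3)[C@@H](C)[C@]2(C)[C@@H](/C=C/C)O1 | intermediate
18 | tert-butyldimethylsilyl ester of 19 | CC(C)(C)[Si](C)(C)OC(=O)[C@]1(C)[C@H]2CCC3(OCCO3)[C@@H](C)[C@]2(C)C=C[C@@H]1C | intermediate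
19 | (4S,5R,8S,9S,10S)-3,3-ethylenedioxy-4,5,8,9-tetramethyl-6-ene-trans-decalin-9-carboxylic acid (C11 acid; C9 methyl α, C8 methyl β) | OC(=O)[C@]1(C)[C@H]2CCC3(OCCO3)[C@@H](C)[C@]2(C)C=C[C@@H]1C | intermediate
20 | (4S,5R,8S,9S,10S)-3,3-ethylenedioxy-4,5,8,9-tetramethyl-6-ene-trans-decalin-9-methanol | OC[C@]1(C)[C@H]2CCC3(OCCO3)[C@@H](C)[C@]2(C)C=C[C@@H]1C | intermediate
21 | (4S,5R,8S,9S,10S)-3,3-ethylenedioxy-4,5,8,9-tetramethyl-trans-decalin-9-methanol | OC[C@]1(C)[C@H]2CCC3(OCCO3)[C@@H](C)[C@]2(C)CC[C@@H]1C | intermediate
22 | isofraxidin (7-hydroxy-6,8-dimethoxy-2H-chromen-2-one) | COc1cc2ccc(=O)oc2c(OC)c1O | starting material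
23 | 6,8-dimethoxy-2-oxo-2H-chromen-7-yl trifluoromethanesulfonate | COc1cc2ccc(=O)oc2c(OC)c1OS(=O)(=O)C(F)(F)F | intermediate
24 | 6,8-dimethoxy-7-{[(4S,5R,8S,9S,10S)-3,3-ethylenedioxy-4,5,8,9-tetramethyl-trans-decalin-9-yl]methoxy}-2H-chromen-2-one | COc1cc2ccc(=O)oc2c(OC)c1OC[C@]1(C)[C@H]2CCC3(OCCO3)[C@@H](C)[C@]2(C)CC[C@@H]1C | intermediate
25 | 7-{[(1S,2S,4aR,5S,8aS)-1,2,4a,5-tetramethyl-6-oxodecahydronaphthalen-1-yl]methoxy}-6,8-dimethoxy-2H-chromen-2-one | COc1cc2ccc(=O)oc2c(OC)c1OC[C@]1(C)[C@H]2CCC(=O)[C@@H](C)[C@]2(C)CC[C@@H]1C | target

## Step count and least certain steps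

Total: 14 steps. Longest linear sequence: 13 steps (steps 1–11, 13 and 14, from 1); step 12 prepares 23 from 22.

Step 9 (key step). Most likely to go wrong: the skewed boat may not be reached below the temperature at which the ketene acetal is lost by silyl migration to carbon or by ionisation of the allylic C6–O bond with 1,4-elimination; lactone would then be recovered after work-up. The trans-fused case has no direct precedent.
Fallback, from 11, returning at 19 (open-chain Claisen and metathesis in place of ring contraction):
- Saponification (LiOH, THF–H2O) would give 2-[(6S,7R,8R)-6,7-dimethyl-7-vinyl-1,4-dioxaspiro[4.5]decan-8-yl]propanoic acid F1.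
- Esterification with (E)-but-2-en-1-ol (EDC, DMAP) would give the crotyl ester F2.
- An acyclic Ireland–Claisen rearrangement (LDA, Me3SiCl, THF, −78 to 60 °C) would form the same C8–C9 bond through a chair and give the diene acid F3, with vinyl groups on C5 and C8.
- Ring-closing metathesis (second-generation Grubbs catalyst, CH2Cl2, 40 °C) would close ring B at C6=C7 to give 19.
- Stereocontrol at C8 and C9 is weaker here (ketene acetal geometry and face selection), so diastereomers would have to be separated.

Step 5. Most likely to go wrong: 1,2-addition or enolisation may compete with 1,4-addition at the crowded tetrasubstituted β-carbon, and some addition may occur on the side-chain face.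
Fallback, from 8, returning at 13:
- Hosomi–Sakurai allylation (allyltrimethylsilane, TiCl4, CH2Cl2, −78 °C), reliable for quaternary centres, would give ethyl 2-[(1R,2R,3S)-2-allyl-2,3-dimethyl-4-oxocyclohexyl]propanoate F4.
- Alkene isomerisation (RuHCl(CO)(PPh3)3, toluene, 80 °C) would give the (E)-prop-1-enyl ketone F5.
- Noyori ketalisation would give ketal F6.
- Ozonolysis would cleave the propenyl group to the formyl group of 13.

Step 8. Most likely to go wrong: the facial preference of the substrate may oppose the catalyst, or addition to the neopentyl aldehyde may be slow enough for ethyl transfer to compete. Any 6S product is a diastereomer and separable; by the same token, the minor enantiomer carried from step 2 is converted into a diastereomer here and removed.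
Fallback, from 13, returning at 16:
- Nozaki–Hiyama–Kishi coupling with (E)-1-iodoprop-1-ene (CrCl2, NiCl2 cat., DMF) would give the hydroxy ester as a mixture of C6 epimers F7.
- Dess–Martin oxidation would give the (E)-but-2-enoyl ketone F8.
- Corey–Bakshi–Shibata reduction ((S)-methyl oxazaborolidine, catecholborane, −78 °C; quaternary C5 as the large group) would give 15.
- Lactonisation (PPTS, toluene, 60 °C) would give 16.

Step 13. Most likely to go wrong: the triflyl group may transfer to the alkoxide (S–O cleavage), reductive elimination may be slow at the doubly ortho-substituted aryl palladium alkoxide, and the base may open the coumarin at 80 °C.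
Fallback, from 23, returning at 24:
- Palladium-catalysed exchange of triflate for bromide (KBr, Pd2(dba)3, tBuBrettPhos, toluene, 100 °C) would give 7-bromo-6,8-dimethoxy-2H-chromen-2-one F9.
- F9 would be coupled with 21 by nickel/photoredox etherification at room temperature (NiCl2·glyme, 4,4′-di-tert-butyl-2,2′-bipyridine, [Ir{dF(CF3)ppy}2(dtbbpy)]PF6, quinuclidine, K2CO3, MeCN, blue light) to give 24.

## Further compounds

F1 | step 9 | 2-[(6S,7R,8R)-6,7-dimethyl-7-vinyl-1,4-dioxaspiro[4.5]decan-8-yl]propanoic acid | OC(=O)C(C)[C@H]1CCC2(OCCO2)[C@@H](C)[C@]1(C)C=C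
F2 | step 9 | (E)-but-2-en-1-yl 2-[(6S,7R,8R)-6,7-dimethyl-7-vinyl-1,4-dioxaspiro[4.5]decan-8-yl]propanoate | C/C=C/COC(=O)C(C)[C@H]1CCC2(OCCO2)[C@@H](C)[C@]1(C)C=C
F3 | step 9 | diene acid (4S,5R,8S,9S,10S; ring B of 19 opened between C6 and C7, vinyl groups on C5 and C8) | OC(=O)[C@@](C)([C@@H](C)C=C)[C@H]1CCC2(OCCO2)[C@@H](C)[C@]1(C)C=C
F4 | step 5 | ethyl 2-[(1R,2R,3S)-2-allyl-2,3-dimethyl-4-oxocyclohexyl]propanoate | CCOC(=O)C(C)[C@H]1CCC(=O)[C@@H](C)[C@]1(C)CC=C
F5 | step 5 | ethyl 2-{(1R,2R,3S)-2,3-dimethyl-4-oxo-2-[(E)-prop-1-enyl]cyclohexyl}propanoate | CCOC(=O)C(C)[C@H]1CCC(=O)[C@@H](C)[C@]1(C)/C=C/C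
F6 | step 5 | ethyl 2-{(6S,7R,8R)-6,7-dimethyl-7-[(E)-prop-1-enyl]-1,4-dioxaspiro[4.5]decan-8-yl}propanoate | CCOC(=O)C(C)[C@H]1CCC2(OCCO2)[C@@H](C)[C@]1(C)/C=C/C
F7 | step 8 | ethyl 2-{(6S,7R,8R)-7-[(E)-1-hydroxybut-2-enyl]-6,7-dimethyl-1,4-dioxaspiro[4.5]decan-8-yl}propanoate (C6 epimers) | CCOC(=O)C(C)[C@H]1CCC2(OCCO2)[C@@H](C)[C@]1(C)C(O)/C=C/C
F8 | step 8 | ethyl 2-{(6S,7R,8R)-7-[(E)-but-2-enoyl]-6,7-dimethyl-1,4-dioxaspiro[4.5]decan-8-yl}propanoate | CCOC(=O)C(C)[C@H]1CCC2(OCCO2)[C@@H](C)[C@]1(C)C(=O)/C=C/C
F9 | step 13 | 7-bromo-6,8-dimethoxy-2H-chromen-2-one | COc1cc2ccc(=O)oc2c(OC)c1Br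
A1 | alternative 1 | 2-(diethoxymethyl)-4,6-dimethoxy-5-(decalinylmethoxy)phenol | Oc1c(C(OCC)OCC)cc(OC)c(OC[C@]2(C)[C@H]3CCC4(OCCO4)[C@@H](C)[C@]3(C)CC[C@@H]2C)c1OC
A2 | alternative 1 | 4-[(E)-3,3-diethoxyprop-1-enyl]-2,4-dimethoxy-3-(decalinylmethoxy)cyclobut-2-en-1-one | CCOC(OCC)/C=C/C1(OC)C(OC[C@]2(C)[C@H]3CCC4(OCCO4)[C@@H](C)[C@]3(C)CC[C@@H]2C)=C(OC)C1=O
A3 | alternative 2 | trans-fused 6-ene decalin C11 aldehyde with C3 dioxolane | O=C[C@]1(C)[C@H]2CCC3(OCCO3)[C@@H](C)[C@]2(C)C=C[C@@H]1C
A4 | alternative 2 | (2E,7S,8E,10E)-6,6-ethylenedioxy-2,7,8-trimethyldodeca-2,8,10-trienal | O=C/C(C)=C/CCC1(OCCO1)[C@@H](C)/C(C)=C/C=C/C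
A5 | alternative 3 | 2-hydroxy-5-methoxy-4-(decalinylmethoxy)-3-(pinacolboryl)benzaldehyde | O=Cc1cc(OC)c(OC[C@]2(C)[C@H]3CCC4(OCCO4)[C@@H](C)[C@]3(C)CC[C@@H]2C)c(B2OC(C)(C)C(C)(C)O2)c1O
A6 | alternative 3 | 2-iodo-4-methoxy-5-(decalinylmethoxy)-6-(pinacolboryl)phenyl trifluoromethanesulfonate | FC(F)(F)S(=O)(=O)Oc1c(I)cc(OC)c(OC[C@]2(C)[C@H]3CCC4(OCCO4)[C@@H](C)[C@]3(C)CC[C@@H]2C)c1B1OC(C)(C)C(C)(C)O1
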